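Which flask ends with more product: south-east, with the larger partner charge, or south, with the longer time?

in all of them: substrate 0.10 M
- alder: partner 0.16 M; run made earlier
- oak: partner 0.63 M; run made earlier
- south-east: partner 0.800 M; time 2.0 d
- south: partner 0.200 M; time 4.0 d

- alder (time / h: product / %, substrate / %): 8.00: 0, 62.0; 15.0: 0.7, 57.3; 25.0: 1.5, 53.9; 30.0: 2.5, 52.2; 40.0: 4.1, 50.6; 50.0: 5.4, 49.0
- oak (time / h: product / %, substrate / %): 4.00: 0.5, 28.4; 6.00: 0.7, 23.5; 10.0: 3.2, 18.6; 20.0: 9.5, 13.4; 30.0: 18.1, 9.6; 50.0: 33.3, 5.9

(readings scatter by 0.3 percentage points)

- a reading of substrate is of its free form alone

1. which of the two ends with the higher amount of product, in percent of the substrate charged ("neither" if they lie within 2 percentage points) (south-east / south / neither)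
2. product at the end, in percent of the substrate charged, south-east
3. product at the end, in percent of the substrate charged, south

You can fold both settings into one number. South-east stands at 1.22 on the partner clock, which is partner charge times time as a fraction of that product at the last oak reading, and south stands at 0.610. The claim is that a flask holds the fraction of the charge as product that oak held at the same clock.

Test it on alder. Its last reading stands at 0.254, where the oak readings, interpolated, give 4.90 %, and alder read 5.4 %. So the clock carries product, but it does not carry free substrate: alder ends at 49.0 %, higher than the 18.6 % oak shows at the lower clock of 0.200.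

Continuing the last oak slope, I reckon 41.6 % for south-east and 18.5 % for south, since south-east has twice the clock of south.

The forecast, reasoning that the slow step's rate “scales roughly with free partner”, names south-east, with 40 % (33 % to 47 %) and 17 % (12 % to 23 %). Both of its central values lie below mine.

The flasks give 38.1 % in south-east and 17.4 % in south, so south-east leads.

    substrate + partner ⇌ intermediate A (K = 4.40 /M, k = 0.750 /M/h)
    substrate + partner ⇌ intermediate B (K = 5.30 /M, k = 0.0940 /M/h)
    partner + intermediate A → intermediate C (k = 0.0910 /M/h)
    intermediate C ⇌ intermediate D (K = 0.430, k = 0.00760 /h)
    intermediate D ⇌ intermediate E (K = 0.620, k = 0.0610 /h)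
    intermediate C → product (k = 0.0300 /h)

The gap comes mainly from the partner charge: south-east, given the partner charge of south for its 2.0 d, reads 7.69 % against 38.1 %. On its clock of 1.22, south-east reads 38.1 %, below the 41.6 % I reckoned. South-east at 12 h stands on 0.305, where the oak readings, interpolated, give 6.50 %, and it reads 5.55 %.

All runs were computed from invented constants, and the scatter is random.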